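Readings and results stem from a simulated flask with made-up constants.

3 questions stand on one flask, and I answer them with one clock.

- left-handed product and right-handed product together, in percent of the left-handed substrate and right-handed substrate charged together, at 2.0 h
- excess of left-handed product over right-handed product in the product at 2.0 h
- whether the exchange between left-handed substrate and right-handed substrate keeps pace with the reaction: how far the product's excess at 2.0 h gets from its value without exchange to its value with instant exchange (above 80% keeps pace, below 20% hardly takes part, else lags behind)

the same everywhere: left-handed substrate 27 mM; right-handed substrate 27 mM; free catalyst 5.2 mol%; precatalyst 0.5 mol%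
- north-east: reagent 2 equiv; added ligand 1.4 mM; the very flask that is asked about, followed so far
- south-east: reagent 2 equiv; added ligand 2.8 mM; run made earlier
- flask: reagent 2.00 equiv; added ligand 1.4 mM; time 2.0 h

- north-east (time / min: left-handed product / %, right-handed product / %, left-handed substrate / %): 5.00: 31.3, 3.9, 16.9; 10.0: 40.5, 6.1, 7.2; 15.0: 45.9, 6.8, 4.1; 30.0: 50.6, 12.3, 1.9; 60.0: 51.5, 17.5, 1.7
- south-east (time / min: left-handed product / %, right-handed product / %, left-handed substrate / %): 10.0: 39.5, 5.4, 8.7; 20.0: 45.3, 8.6, 2.9; 30.0: 49.1, 8.8, 2.0; 40.0: 49.5, 12.9, 1.7; 50.0: 50.8, 12.8, 1.8

(standard deviation of a reading: 1 percentage point)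

- free catalyst is single-handed; left-handed substrate and right-handed substrate are mirror images of each other, charged as a racemate, each of them at the stated concentration
- the analysis behind the earlier runs scatters by 1 percentage point, standard deviation
- an excess is the difference of the two amounts in percent of their sum
- an excess is below zero if the other one leads

The flask is the north-east run carried on to 2.0 h. Its reagent equals both substrates together and each product costs one reagent, so the fraction x of substrate left is also the fraction of reagent left: x is 1 minus both products. By 30.0 min the left-handed substrate reads 1.9%, so I freeze the catalyst, which each turn gives back, and let right-handed substrate meet reagent in equal amounts. The rate is then κ times x times x, and 1/x climbs straight in time, as in step-growth with balanced end groups. From x = 37.1% at 30.0 min and 31.0% at 60.0 min, κ is 0.0177 min⁻¹.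

That is the weak link, a small difference of noisy readings. The south-east run, with twice the added ligand, gives 0.0186 min⁻¹, but it is a different recipe, so I don't average it in and keep the north-east value, 0.0177 min⁻¹: the late clock, the gain of 1/x per minute.

Then x reaches 23.3% and y 76.7%. Left-handed product plus its substrate reads 53.2%, which gives an excess of 38.8%. With that product capped at half the charge, the excess is 30.4%. The selectivity factor read at 20.0 min in the south-east run is 15.1, so instant exchange gives 87.6%. My excess lies 14.6% of the way, less than 20%.

The forecast says 77%, 38%, below my excess, and hardly takes part, since “Exchange covers well under 20% of that gap”.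

    left-handed substrate + racemization catalyst ⇌ right-handed substrate + racemization catalyst, rate k1*[racemization catalyst]*[left-handed substrate] forward; the back reaction follows from the equilibrium constant (k = 0.204 M⁻¹ s⁻¹)
    reagent + free catalyst + left-handed substrate → free catalyst + left-handed product (k = 68.3 M⁻² s⁻¹)
    precatalyst ⇌ racemization catalyst (K = 29.0, k = 3.38 × 10⁻⁴ s⁻¹)
    reagent + free catalyst + right-handed substrate → free catalyst + right-handed product (k = 4.50 M⁻² s⁻¹)
    free catalyst + added ligand ⇌ idle complex (K = 285 M⁻¹, k = 0.892 M⁻¹ s⁻¹)

The flask gives 76.9% and 37.7%, and exchange hardly takes part, at 8.3% of the way. Free catalyst stands at 77.2% of its charge at 0.200 h and 76.6% at 2.00 h. With 3.5 mM of added ligand, free catalyst is 55.0%, so the clock scales to 0.0127 min⁻¹. Drawn from the same line's start, it puts x at 27.1%, and that flask ends with 26.6% of its reagent left.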